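The readings are simulated for an exercise; the scatter is artificial.

At each time of reading I look first at the fraction of substrate left in the flask, not at the fraction made: if its logarithm falls evenly with time, the first step keeps one pace.

| setting | epsilon | flask |
|---|---|---|
| substrate | 0.010 M | 0.010 M |
| reagent | 9.5 mM | 9.50 mM |
| free catalyst | 50 µM | 50 µM |
| second catalyst | 8.4 µM | 8.4 µM |
| impurity | 2.7 µM | 2.7 µM |
| added ligand | 96 µM | 96 µM |
| remark | the very flask that is asked about, followed so far |  |

epsilon run (percent of the substrate charged)

| time / s | product / % | substrate / % |
|---|---|---|
| 10.0 | 0.9 | 95.4 |
| 20.0 | 3.5 | 91.0 |
| 50.0 | 13.3 | 79.0 |
| 120 | 35.1 | 57.2 |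

(standard deviation of a reading: 0.3 percentage points)

* apparent order in free catalyst when 30% of the substrate are converted (percent change of the rate of making product for one percent more free catalyst charged)
* apparent order in reagent when 30% of the substrate are converted (percent change of the rate of making product for one percent more reagent charged)

- candidate steps: second catalyst + impurity -> spent catalyst; free catalyst + added ligand <-> idle complex; substrate + free catalyst -> free catalyst + intermediate; reagent + second catalyst + intermediate -> second catalyst + product
- no earlier run changes the charge of free catalyst; that part of a forecast is a guess
- "the catalyst" is free catalyst with its forms; second catalyst is a second catalyst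
- no earlier run changes the charge of reagent; that part of a forecast is a guess

It does fall evenly in this flask. The reading at 10.0 s gives 0.283 min⁻¹ and the reading at 120 s gives 0.279 min⁻¹, which I carry on as the decay constant of the substrate: the part of what is left that goes per unit time, a pseudo-first-order constant. So I read the free catalyst as steady over these readings.

In the first instants the substrate reacts faster than product appears: at 10.0 s the readings of this flask put 4.60% of the substrate as reacted, more than the 0.9% of product, and I read the difference as intermediate. In the middle the intermediate holds level, at 7.70% at 50.0 s and 7.70% at 120 s. Product gained between those readings, taken per unit time and per intermediate, gives a clearance constant of 2.43 min⁻¹, faster than the decay constant by a factor 8.71.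

The decay constant puts 30% conversion, as asked, at 1.28 min. There I expect product to follow the substrate left, with the reagent holding a share of about the inverse factor, so my order in reagent is 0.115. Toward the end I expect the reagent to matter more: charged at 0.950 of the substrate, it is the limiting reagent, and by the candidate step the clearance goes with its fraction left.

For the catalyst, the decay constant does not show how much is bound. With 96 µM of added ligand against 50 µM of catalyst, the order runs from one for weak binding up to 2.09 for tight binding, and I guess the middle, 1.54.

The forecast gives 1.25 in free catalyst and 0.06 in reagent, both lower than my figures, remarking “The runs do not fix Kd”. The flask gives 1.5 in free catalyst and 0.19 in reagent.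

    second catalyst + impurity → spent catalyst (k = 7.90 × 10⁶ M⁻¹ s⁻¹)
    free catalyst + added ligand ⇌ idle complex, settled at all times (K = 1.10 × 10⁵ M⁻¹)
    substrate + free catalyst → free catalyst + intermediate (k = 650 M⁻¹ s⁻¹)
    reagent + second catalyst + intermediate → second catalyst + product (k = 9.20 × 10⁵ M⁻² s⁻¹)

Free catalyst stands at 14.6% of the catalyst charged at 0.600 min, with idle complex at 85.4%, and free catalyst is still 14.6% at 6.00 min. The decay constant puts the substrate left at 6.00 min at 18.7%, and the flask holds 18.2%.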